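The easy step is the binding, so we start there. In this flask first complex falls back far faster than it goes on, and so does second complex, so we treat both binding steps as at equilibrium.

    starting material + free enzyme ⇌ first complex (K1 = 220 M⁻¹, k1 = 49100 M⁻¹ s⁻¹)
    second substrate + loaded enzyme ⇌ second complex (K2 = 16 M⁻¹, k2 = 1.49 × 10⁵ M⁻¹ min⁻¹)
    second complex → free enzyme + target (k3 = 555 min⁻¹)
    first complex → loaded enzyme + first product (k4 = 623 min⁻¹)

starting material 16 mM; second substrate 80.0 mM; free enzyme 0.82 µM; time 25 min

- the reaction counts as stopped when no species that holds the starting material changes by six tenths of a point or more over the second half of the time
- run time (flask): 25 min

- at 25 min, what has stopped the reaction, if anything has (no working catalyst is left / the second substrate has run out first / all of the starting material has reacted / forward and back rates have come level / it is still moving)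
- conversion of starting material at 25 min
- amount of target at 25 min, in percent of the starting material charged

The bench rule says that substrate in excess saturates the enzyme, which then turns at 294 min⁻¹. That gives 37.6% of the starting material here. But the rule needs each equilibrium constant times its c(substrate) to lie far above one, and at the start of this flask those products are 3.5 and 1.3, so the second step stands at the rule's border.

We therefore time one cycle. A pass through first complex lasts 0.0963 s, and the free enzyme standing beside it at equilibrium stretches this to 0.124 s. A pass through second complex lasts 0.108 s, and the loaded enzyme beside it stretches this to 0.193 s. The inverse of the sum is the cycle rate, the passes one catalyst makes per minute with binding at equilibrium (its turnover frequency): 190 min⁻¹.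

In this flask, at the charges, that reckons to 3.89 mM of target in the given time, or 24.3%. This is less than the charge of starting material, and both product steps are one-way, so we expect the flask still moving. The catalyst is far less than this amount, so yield should equal conversion. With that much of both substrates consumed, the cycle rate reckons to 182 min⁻¹, which held over the whole time would give 23.3%. We commit to the span between the two figures.

The forecast's answer is that it is still moving, “with nothing exhausted and the last step irreversible”, and it gives 23.4% conversion (22.5% to 24.3%) and 23.4% target, near the low end of our span. In the simulation of this flask, it is still moving, with 23.4% conversion and 23.4% target.

In this flask at 12.4 min first complex falls back 21 times faster than it goes on, and second complex 17 times. At 12.5 min first complex holds 29.3% of the catalyst in this flask and loaded enzyme 27.9%. For the neighbour flask with 32 mM of second substrate, the cycle rate at the charges is 135 min⁻¹, which gives 17.4%. That flask's computed conversion is 16.4%.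

Its constants were drawn at random within sensible limits.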